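**Retrosynthetic overview**
- The lactone is planned as its isochroman, one oxidation level lower at C1 and with O8 as its methyl ether. Late oxidation of C1 and cleavage of the O8 methyl group return the target.
- The isochroman is cut at C3–C4. C4 becomes the carbene carbon of an aryl aldehyde tosylhydrazone, and C3 is an untouched OCH2 group of a dodecane-1,12-diol monoether. Ring B is the only ring formed; ring A is bought.
- Enabling feature: the chain C4–C4a–C8a–C1–O2–C3 spans two ortho positions of ring A, so a radical at C4 reaches a C3–H bond (1,6-HAT), and O2 weakens that bond. The methoxy groups at C6 and C8 are para and ortho to C8a, so C1 is a 2,4-dimethoxybenzyl ether carbon that DDQ oxidises selectively afterwards.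
- The cyclisation precursor comes from an sp2–sp3 Suzuki–Miyaura coupling (C8a–C1) of an alkoxymethyltrifluoroborate made from the diol. The primary alcohol carries no protecting group.

Key step: step 4

Assumption: precedent does not fix the sense of induction of the chiral cobalt porphyrin for this ring size, so the first experiment selects the ligand enantiomer that gives the R centre (both derive from the two commercial enantiomers of 2,2-dimethylcyclopropanecarboxamide); atom numbers are those of the isochroman skeleton (C1, O2, C3, C4, C4a to C8a), ring A is the arene and ring B the oxygen ring.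

**Step 1**
Reactants: 1 dodecane-1,12-diol; 2 potassium (bromomethyl)trifluoroborate
Product: 3 potassium trifluoro{[(12-hydroxydodecyl)oxy]methyl}borate
Conditions: 1 (4 equiv), NaH (3 equiv), THF, 0 °C to rt; trituration with warm Et2O
Reagents that add atoms: none
Why: Williamson-type SN2 displacement of bromide by the mono-alkoxide is the known route to alkoxymethyltrifluoroborates; the excess of symmetrical diol should keep double substitution low, and the salt is freed from neutral diol by trituration.

**Step 2**
Reactants: 3 potassium trifluoro{[(12-hydroxydodecyl)oxy]methyl}borate; 4 2-bromo-3,5-dimethoxybenzaldehyde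
Product: 5 2-{[(12-hydroxydodecyl)oxy]methyl}-3,5-dimethoxybenzaldehyde
Conditions: Pd(OAc)2 (3 mol %), RuPhos (6 mol %), Cs2CO3 (3 equiv), dioxane/H2O 10:1, 100 °C
Reagents that add atoms: none
Why: This is an sp2–sp3 Suzuki–Miyaura coupling of an alkoxymethyltrifluoroborate, a nucleophile without β-hydrogen, with an aryl bromide whose oxidative addition to zerovalent palladium is helped by the ortho formyl group; the aldehyde and the free alcohol should be tolerated.

**Step 3**
Reactants: 5 2-{[(12-hydroxydodecyl)oxy]methyl}-3,5-dimethoxybenzaldehyde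
Product: 6 (E)-N'-[2-{[(12-hydroxydodecyl)oxy]methyl}-3,5-dimethoxybenzylidene]-4-methylbenzenesulfonohydrazide
Conditions: TsNHNH2 (1.05 equiv), MeOH, rt
Reagents that add atoms: 4-methylbenzenesulfonohydrazide, Cc1ccc(cc1)S(=O)(=O)NN
Why: Condensation of an aromatic aldehyde with tosylhydrazide should give the E-hydrazone, and no other group in the molecule reacts.

**Step 4**
Reactants: 6 (E)-N'-[2-{[(12-hydroxydodecyl)oxy]methyl}-3,5-dimethoxybenzylidene]-4-methylbenzenesulfonohydrazide
Product: 8 11-[(3R)-6,8-dimethoxy-3,4-dihydro-1H-isochromen-3-yl]undecan-1-ol, via aryldiazomethane 7 (not isolated)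
Conditions: [Co(3,5-DitBu-ChenPhyrin)] (5 mol %), Cs2CO3 (1.5 equiv), 1,4-dioxane (0.02 M), 50 °C, N2
Reagents that add atoms: none
Why: Proposed new method: Bamford–Stevens loss of sulfinate from 6 releases aryldiazomethane 7 slowly, the divalent cobalt metalloradical takes it up with loss of N2 to give a benzylic radical at C4 bound to trivalent cobalt, this radical abstracts one C3–H through a seven-membered transition state (1,6-HAT), and the O2-stabilised C3 radical then attacks C4 in a homolytic substitution that forms C3–C4 and returns divalent cobalt. The closest known reaction types are the enantioselective cobalt-metalloradical 1,5-C–H alkylation of aryldiazomethanes made in situ from sulfonylhydrazones (2-substituted indolines with a CH2 next to the new stereocentre), the achiral [Co(TPP)] reactions of ortho-(allyloxymethyl)aryl carbene radicals that begin with HAT from the same OCH2 position, and the 1,6-C–H insertion of donor carbenes under Rh2(R-PTAD)4 that gives isochromans; the new element is the enantioselective 1,6-variant at an unbranched alkyl ether. Ring B closes in a 6-exo-tet radical substitution at C4, with cobalt as the exocyclic leaving group. The C3 stereocentre is controlled by the chiral cavity of the D2-symmetric amidoporphyrin, which should select the pro-S hydrogen of the OCH2 group in the HAT and hold the radical so that ring closure is faster than rotation, giving net retention and the R configuration. Site selectivity is needed against the weak C1–H bonds and the remote CH2 groups: C1–H can be reached only through a strained five-membered transition state that would lead to a benzocyclobutene, and the chain CH2 groups beyond C3 lack the O2 lone pair and need larger transition states. Chemoselectivity against ylide formation at O2, O–H insertion at the free alcohol and carbene dimerisation is expected from the radical, non-electrophilic character of the cobalt carbene, the dilution and the slow release of 7.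

**Step 5**
Reactants: 8 11-[(3R)-6,8-dimethoxy-3,4-dihydro-1H-isochromen-3-yl]undecan-1-ol
Product: 10 (3R)-3-(11-hydroxyundecyl)-6,8-dimethoxy-3,4-dihydro-1H-isochromen-1-one, via lactol 9 (not isolated)
Conditions: DDQ (20 mol %), MnO2 (10 equiv), CH2Cl2/H2O 20:1, rt
Reagents that add atoms: water, O
Why: This is an oxidative benzylic ether C–H cleavage in which DDQ abstracts hydride only at C1 (a 2,4-dimethoxybenzyl ether carbon), water gives lactol 9, and MnO2 both re-oxidises the hydroquinone (catalytic-DDQ protocol) and oxidises the benzylic lactol to the lactone; the saturated primary alcohol, C4 and the C3 stereocentre should stay untouched.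

**Step 6**
Reactants: 10 (3R)-3-(11-hydroxyundecyl)-6,8-dimethoxy-3,4-dihydro-1H-isochromen-1-one
Product: 11 (3R)-8-hydroxy-3-(11-hydroxyundecyl)-6-methoxy-3,4-dihydro-1H-isochromen-1-one
Conditions: BCl3 (3 equiv), CH2Cl2, −78 to 0 °C; aq NaHCO3
Reagents that add atoms: none
Why: This is a chelation-controlled aryl methyl ether cleavage: BCl3 binds between the lactone carbonyl oxygen and the peri oxygen O8, so only the C8 methyl ether is cleaved, the C6 methoxy group, the lactone and C3 are not affected, and the borate of the primary alcohol hydrolyses on work-up.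

**Compound list**
1 | dodecane-1,12-diol | OCCCCCCCCCCCCO | starting material
2 | potassium (bromomethyl)trifluoroborate | [K+].F[B-](F)(F)CBr | starting material
3 | potassium trifluoro{[(12-hydroxydodecyl)oxy]methyl}borate | [K+].F[B-](F)(F)COCCCCCCCCCCCCO | intermediate
4 | 2-bromo-3,5-dimethoxybenzaldehyde | COc1cc(C=O)c(Br)c(OC)c1 | starting material
5 | 2-{[(12-hydroxydodecyl)oxy]methyl}-3,5-dimethoxybenzaldehyde | COc1cc(C=O)c(COCCCCCCCCCCCCO)c(OC)c1 | intermediate
6 | (E)-N'-[2-{[(12-hydroxydodecyl)oxy]methyl}-3,5-dimethoxybenzylidene]-4-methylbenzenesulfonohydrazide | COc1cc(/C=N/NS(=O)(=O)c2ccc(C)cc2)c(COCCCCCCCCCCCCO)c(OC)c1 | intermediate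
7 | 12-{[2-(diazomethyl)-4,6-dimethoxybenzyl]oxy}dodecan-1-ol (not isolated) | COc1cc(C=[N+]=[N-])c(COCCCCCCCCCCCCO)c(OC)c1 | intermediate
8 | 11-[(3R)-6,8-dimethoxy-3,4-dihydro-1H-isochromen-3-yl]undecan-1-ol | COc1cc(OC)c2c(c1)C[C@@H](CCCCCCCCCCCO)OC2 | intermediate
9 | (3R)-3-(11-hydroxyundecyl)-6,8-dimethoxy-3,4-dihydro-1H-isochromen-1-ol, both C1 epimers (not isolated) | COc1cc(OC)c2c(c1)C[C@@H](CCCCCCCCCCCO)OC2O | intermediate
10 | (3R)-3-(11-hydroxyundecyl)-6,8-dimethoxy-3,4-dihydro-1H-isochromen-1-one | COc1cc(OC)c2c(c1)C[C@@H](CCCCCCCCCCCO)OC2=O | intermediate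
11 | (3R)-8-hydroxy-3-(11-hydroxyundecyl)-6-methoxy-3,4-dihydro-1H-isochromen-1-one | COc1cc(O)c2c(c1)C[C@@H](CCCCCCCCCCCO)OC2=O | target

**Totals**
- Total step count: 6.
- Longest linear sequence: 6 steps (1 to 3 to 5 to 6 to 8 to 10 to 11).

**Steps most likely to fail**

Step 4.
- Risk: the hydrogen-atom transfer through the seven-membered transition state may be slower than bimolecular decay of the carbene radical (azine and stilbene formation). It may also lose out to fragmentation of the C3 radical at the O2–C1 bond. Discrimination between the two enantiotopic hydrogens may be weak in the larger ring.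
- Fallback (known chemistry, sets out from 1, comes back at 8): 1 is monosilylated (TBDPSCl, imidazole, excess 1) to 12-[(tert-butyldiphenylsilyl)oxy]dodecan-1-ol F1. Oxidation (TEMPO, PhI(OAc)2) gives 12-[(tert-butyldiphenylsilyl)oxy]dodecanal F2. A Corey–Chaykovsky reaction with dimethylsulfonium methylide gives racemic 2-{11-[(tert-butyldiphenylsilyl)oxy]undecyl}oxirane F3. Hydrolytic kinetic resolution with (R,R)-[Co(salen)(OAc)] (salen = N,N'-bis(3,5-di-tert-butylsalicylidene)cyclohexane-1,2-diaminate) and 0.55 equiv of water should leave (2R)-2-{11-[(tert-butyldiphenylsilyl)oxy]undecyl}oxirane F4. Opening at the CH2 terminus with 3,5-dimethoxyphenylmagnesium bromide under CuI catalysis gives (2R)-13-[(tert-butyldiphenylsilyl)oxy]-1-(3,5-dimethoxyphenyl)tridecan-2-ol F5. An oxa-Pictet–Spengler reaction with dimethoxymethane and BF3·OEt2 closes ring B at the position ortho and para to the methoxy groups and gives (3R)-3-{11-[(tert-butyldiphenylsilyl)oxy]undecyl}-6,8-dimethoxy-3,4-dihydro-1H-isochromene F6. TBAF then gives 8.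

Step 2.
- Risk: transmetalation at the doubly ortho-substituted arylpalladium bromide may be slow, so protodeboronation of the trifluoroborate and hydrodebromination of the aryl bromide take over.
- Fallback (sets out from 1, comes back at 5): commercial 2-bromo-4,6-dimethoxybenzaldehyde is reduced (NaBH4, MeOH) to (2-bromo-4,6-dimethoxyphenyl)methanol F7. SOCl2 in CH2Cl2 at 0 °C converts it into 1-bromo-2-(chloromethyl)-3,5-dimethoxybenzene F8, which is used crude. Williamson etherification with the mono-alkoxide of excess 1 (NaH, THF/DMF) gives 12-[(2-bromo-4,6-dimethoxybenzyl)oxy]dodecan-1-ol F9. Bromine–lithium exchange (nBuLi, 2.2 equiv, THF, −78 °C) and a DMF quench give 5.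

Step 5.
- Risk: the C1 oxocarbenium ion may be captured by the free primary alcohol of a second molecule (oligomeric acetals). The sequence may also stall at the lactol stage, or the electron-rich ring A may be degraded oxidatively.
- Fallback (sets out from 8, comes back at 10): stoichiometric DDQ in CH2Cl2/pH 7 buffer is used, and lactol 9 is isolated. Its open hydroxy-aldehyde tautomer is oxidised under Pinnick conditions (NaClO2, NaH2PO4, 2-methyl-2-butene, tBuOH/H2O), which leave alcohols untouched. This gives 2-[(2R)-2,13-dihydroxytridecyl]-4,6-dimethoxybenzoic acid F10. Acid-catalysed lactonisation (TsOH cat., toluene, rt) through the secondary hydroxyl group gives 10.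

**Further compounds**
F1 | step 4 | 12-[(tert-butyldiphenylsilyl)oxy]dodecan-1-ol | OCCCCCCCCCCCCO[Si](c1ccccc1)(c1ccccc1)C(C)(C)C
F2 | step 4 | 12-[(tert-butyldiphenylsilyl)oxy]dodecanal | O=CCCCCCCCCCCCO[Si](c1ccccc1)(c1ccccc1)C(C)(C)C
F3 | step 4 | 2-{11-[(tert-butyldiphenylsilyl)oxy]undecyl}oxirane (racemic) | CC(C)(C)[Si](c1ccccc1)(c1ccccc1)OCCCCCCCCCCCC1CO1
F4 | step 4 | (2R)-2-{11-[(tert-butyldiphenylsilyl)oxy]undecyl}oxirane | CC(C)(C)[Si](c1ccccc1)(c1ccccc1)OCCCCCCCCCCC[C@@H]1CO1
F5 | step 4 | (2R)-13-[(tert-butyldiphenylsilyl)oxy]-1-(3,5-dimethoxyphenyl)tridecan-2-ol | COc1cc(OC)cc(C[C@H](O)CCCCCCCCCCCO[Si](c2ccccc2)(c2ccccc2)C(C)(C)C)c1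
F6 | step 4 | (3R)-3-{11-[(tert-butyldiphenylsilyl)oxy]undecyl}-6,8-dimethoxy-3,4-dihydro-1H-isochromene | COc1cc(OC)c2c(c1)C[C@@H](CCCCCCCCCCCO[Si](c3ccccc3)(c3ccccc3)C(C)(C)C)OC2
F7 | step 2 | (2-bromo-4,6-dimethoxyphenyl)methanol | COc1cc(Br)c(CO)c(OC)c1
F8 | step 2 | 1-bromo-2-(chloromethyl)-3,5-dimethoxybenzene | COc1cc(Br)c(CCl)c(OC)c1
F9 | step 2 | 12-[(2-bromo-4,6-dimethoxybenzyl)oxy]dodecan-1-ol | COc1cc(Br)c(COCCCCCCCCCCCCO)c(OC)c1
F10 | step 5 | 2-[(2R)-2,13-dihydroxytridecyl]-4,6-dimethoxybenzoic acid | COc1cc(OC)c(C(=O)O)c(C[C@H](O)CCCCCCCCCCCO)c1
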